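**Retrosynthetic overview**
- Dicitrinone G is cut at the C7–CH2–C7′ bridge into the dihydroisocoumarin half, the quinone methide half and one carbon from formaldehyde; the bridge is made through the Mannich base and ortho-quinone methide of the lactone half.
- The quinone methide half comes from the same lactone (lactone → lactol → loss of water), so one compound feeds both halves.
- The lactone half is cut into a trans-α,β-dimethyl-β-lactone and the trianion of methyl 3,5-dioxoheptanoate: C4a–C5 acylation, C4a–C8a aldol aromatisation, relactonisation.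
- The β-lactone comes from meso cis-2,3-dimethyloxirane and CO by an enantioselective ring-expansion carbonylation, which sets both stereocentres; the diketo ester comes from methyl acetoacetate and methyl propanoate.
- Ring order: oxetanone (step 1), then the benzene ring and the six-membered lactone (step 3); the heterocycle of the quinone methide is that same ring, reduced at C1 (step 4).

Assumption: whichever antipode of [(salcy)Cr(THF)2][Co(CO)4] (salcy = N,N'-bis(3,5-di-tert-butylsalicylidene)-trans-1,2-cyclohexanediamine dianion) gives the (3R,4R) lactone is meant; the first run shows the sense, and carbon monoxide, formaldehyde and dimethylamine are treated as reagents.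

**Step 1**
Reactants: 1 cis-2,3-dimethyloxirane (meso)
Product: 2 (3R,4R)-3,4-dimethyloxetan-2-one
Conditions: [(salcy)Cr(THF)2][Co(CO)4] (2 mol%, catalyst enantiomer chosen to give 2), CO (60 bar), DME, 22 °C, 24 h
Reagents that add atoms: carbon monoxide, [C-]#[O+]
Why: Ring-expansion carbonylation of an epoxide (enantioselective desymmetrisation of a meso epoxide): the chiral trivalent chromium Lewis acid activates one of the two enantiotopic C–O bonds, Co(CO)4− opens it with inversion at the (S)-carbon, CO inserts by alkyl migration and the retained alkoxide closes on the acyl cobalt, so the cis epoxide gives the trans lactone with C3 (new C–C bond, inversion) and C4 (untouched C–O bond) set together; any shortfall in enantiomeric purity can be made up by recrystallising 8.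

**Step 2**
Reactants: 3 methyl 3-oxobutanoate (methyl acetoacetate), 4 methyl propanoate
Product: 5 methyl 3,5-dioxoheptanoate
Conditions: 3 (2.0 equiv), LiN(iPr)2 (4.2 equiv), THF, 0 °C; 4 (1.0 equiv), 0 → 25 °C; aq. HCl
Reagents that add atoms: none
Why: Claisen condensation of the acetoacetate dianion at its γ-carbon with an ester (dianion γ-acylation), the second equivalent of dianion taking up the proton of the more acidic product.

**Step 3**
Reactants: 5 methyl 3,5-dioxoheptanoate, 2 (3R,4R)-3,4-dimethyloxetan-2-one
Product: 8 (3R,4S)-6,8-dihydroxy-3,4,5-trimethyl-3,4-dihydro-1H-isochromen-1-one, via tetraketide hydroxy ester 6 (not isolated), via resorcylate hydroxy ester 7 (not isolated)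
Conditions: 5 (2.0 equiv), LiN(iPr)2 (6.2 equiv), THF, −78 → 0 °C; 2 (1.0 equiv), −78 → −20 °C; AcOH to pH 9, MeOH–H2O, 25 °C; then 2 M HCl, 45 °C
Reagents that add atoms: none
Why: Proposed new method: the terminal (C6) carbanion of the trianion of 5, its hardest and most basic site, should attack the strained acyl carbon of 2 (acyl–oxygen cleavage) faster than it removes the α-proton or displaces at the hindered secondary C4; the new ketone is at once deprotonated between its two carbonyls, which shields the adjacent stereocentre from enolisation and the β-alkoxide from retro-aldol; at pH 9 the C2 carbon of the β-keto ester end adds to that ketone (six-membered intramolecular aldol, the polyketide cyclisation mode) and loss of water gives the benzene ring irreversibly; acid then closes the six-membered lactone on the untouched secondary alcohol, so both stereocentres of 2 pass unchanged into 8 (the α-carbon descriptor changes from R to S only because the acyl neighbour becomes an aryl neighbour of lower priority); the closest known reaction types are the acylation of β,δ-diketo ester trianions with simple esters followed by aldol closure to β-resorcylates, and the Claisen-type opening of β-lactones by lithium ester enolates, which have not been combined or shown with a stereodefined α,β-disubstituted β-lactone.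

**Step 4**
Reactants: 8 (3R,4S)-6,8-dihydroxy-3,4,5-trimethyl-3,4-dihydro-1H-isochromen-1-one
Product: 10 (3R,4S)-6-hydroxy-3,4,5-trimethyl-3,4-dihydroisochromen-8-one (decarboxycitrinin), via lactol 9 (not isolated)
Conditions: i-Bu2AlH (3.5 equiv), CH2Cl2–toluene, −78 °C; then 1 M HCl, THF, 0 → 25 °C
Reagents that add atoms: none
Why: Partial reduction of a lactone to the lactol with i-Bu2AlH (two equivalents go to the phenols, the chelated aluminium hemiacetal resists further reduction at −78 °C), then acid-promoted loss of water from the 8-hydroxy lactol to the quinone methide, the dehydration that links citrinin and its hydrate; C3 and C4 are not touched.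

**Step 5**
Reactants: 8 (3R,4S)-6,8-dihydroxy-3,4,5-trimethyl-3,4-dihydro-1H-isochromen-1-one, 10 (3R,4S)-6-hydroxy-3,4,5-trimethyl-3,4-dihydroisochromen-8-one
Product: 12 Dicitrinone G, via Mannich base 11 (not isolated)
Conditions: 8 (1.0 equiv), 37% aq. CH2O (1.0 equiv), 40% aq. Me2NH (1.1 equiv), EtOH, 25 °C; evaporate; then 10 (1.0 equiv), 1,4-dioxane, 90 °C, N2 sweep
Reagents that add atoms: formaldehyde, C=O; dimethylamine, CNC (held only in 11 and lost again)
Why: Phenolic Mannich reaction at C7, the only free ring position of 8, then thermal loss of dimethylamine gives an ortho-quinone methide that is trapped in a Michael addition by C7 of 10, the central carbon of a vinylogous 1,3-diketone; no stereocentre is involved.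

**Compound list**
1 | cis-2,3-dimethyloxirane (meso, 2R,3S) | C[C@H]1O[C@H]1C | starting material
2 | (3R,4R)-3,4-dimethyloxetan-2-one | C[C@H]1OC(=O)[C@@H]1C | intermediate
3 | methyl 3-oxobutanoate (methyl acetoacetate) | CC(=O)CC(=O)OC | starting material
4 | methyl propanoate | CCC(=O)OC | starting material
5 | methyl 3,5-dioxoheptanoate | CCC(=O)CC(=O)CC(=O)OC | intermediate
6 | methyl (8R,9R)-9-hydroxy-6,8-dimethyl-3,5,7-trioxodecanoate (C6 epimers and enol forms, formed as lithium polyenolate) | C[C@@H](O)[C@@H](C)C(=O)C(C)C(=O)CC(=O)CC(=O)OC | intermediate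
7 | methyl 4,6-dihydroxy-2-[(2S,3R)-3-hydroxybutan-2-yl]-3-methylbenzoate | C[C@@H](O)[C@@H](C)c1c(C)c(O)cc(O)c1C(=O)OC | intermediate
8 | (3R,4S)-6,8-dihydroxy-3,4,5-trimethyl-3,4-dihydro-1H-isochromen-1-one | Oc1cc(O)c(C)c2c1C(=O)O[C@H](C)[C@H]2C | intermediate
9 | (3R,4S)-3,4,5-trimethyl-3,4-dihydro-1H-isochromene-1,6,8-triol (lactol, both C1 epimers) | Oc1cc(O)c(C)c2c1C(O)O[C@H](C)[C@H]2C | intermediate
10 | (3R,4S)-6-hydroxy-3,4,5-trimethyl-3,4-dihydroisochromen-8-one (decarboxycitrinin) | CC1=C2C(=CO[C@H](C)[C@H]2C)C(=O)C=C1O | intermediate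
11 | (3R,4S)-7-[(dimethylamino)methyl]-6,8-dihydroxy-3,4,5-trimethyl-3,4-dihydro-1H-isochromen-1-one | CN(C)Cc1c(O)c(C)c2c(c1O)C(=O)O[C@H](C)[C@H]2C | intermediate
12 | Dicitrinone G, (3R,4S)-7-{[(3R,4S)-6-hydroxy-3,4,5-trimethyl-8-oxo-3,4-dihydroisochromen-7-yl]methyl}-6,8-dihydroxy-3,4,5-trimethyl-3,4-dihydro-1H-isochromen-1-one | CC1=C2C(=CO[C@H](C)[C@H]2C)C(=O)C(Cc2c(O)c(C)c3c(c2O)C(=O)O[C@H](C)[C@H]3C)=C1O | target

**Totals**
Total step count: 5. Longest linear sequence: 4 steps (1 → 2 → 8 → 10 → 12).

**Steps most likely to fail**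

Step 3 (the proposed new step). The trianion may deprotonate 2 and scramble trans to cis, the hindered ketone may be slow in the aldol closure, or the δ-hydroxy diketone may close to a dihydropyranone instead. The fallback uses known chemistry, sets out from 2 and comes back at 8. Compound 2 is opened with NaOMe (5 mol%) in MeOH at 0 °C to methyl (2R,3R)-3-hydroxy-2-methylbutanoate F1, which is silylated (TBSCl, imidazole, DMF) to methyl (2R,3R)-3-[(tert-butyldimethylsilyl)oxy]-2-methylbutanoate F2. F2 acylates the trianion of 5 (LiN(iPr)2, THF, −78 °C), the established ester version of this condensation, to give methyl (8R,9R)-9-[(tert-butyldimethylsilyl)oxy]-6,8-dimethyl-3,5,7-trioxodecanoate F3. Aqueous KHCO3 in MeOH closes the benzene ring to methyl 2-[(2S,3R)-3-[(tert-butyldimethylsilyl)oxy]butan-2-yl]-4,6-dihydroxy-3-methylbenzoate F4, and aqueous HCl in MeOH removes the silyl group and closes the lactone to 8.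

Step 4. The free phenols may slow the reduction or the lactol may be reduced further. The fallback sets out from 8 and comes back at 10 by over-reduction and selective re-oxidation. LiAlH4 (THF, 0 → 65 °C) reduces 8 fully to 4-(hydroxymethyl)-5-[(2S,3R)-3-hydroxybutan-2-yl]-6-methylbenzene-1,3-diol F5. Activated MnO2 (EtOAc, 25 °C) oxidises only the ortho-hydroxybenzylic alcohol to 2,4-dihydroxy-6-[(2S,3R)-3-hydroxybutan-2-yl]-5-methylbenzaldehyde F6, which closes and loses water with catalytic CF3CO2H in CH2Cl2 to give 10.

Step 5. Compound 10 may be attacked by dimethylamine or may be too sensitive at 90 °C, and the open product may cyclise further. The fallback sets out from 8 and comes back at 12 by homo-coupling first and differentiating the halves afterwards. Compound 8 (2 equiv) and aqueous CH2O (1 equiv) in AcOH with catalytic H2SO4 at 60 °C give the symmetric 7,7'-methylenebis[(3R,4S)-6,8-dihydroxy-3,4,5-trimethyl-3,4-dihydro-1H-isochromen-1-one] F7. i-Bu2AlH in deficit (5.2 equiv: four for the phenols, about one for a single lactone) at −78 °C gives the mono-lactol (3R,4S)-7-{[(3R,4S)-1,6,8-trihydroxy-3,4,5-trimethyl-3,4-dihydro-1H-isochromen-7-yl]methyl}-6,8-dihydroxy-3,4,5-trimethyl-3,4-dihydro-1H-isochromen-1-one F8, which loses water on acid work-up to give 12; unchanged F7 is recycled.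

**Further compounds**
F1 | step 3 | methyl (2R,3R)-3-hydroxy-2-methylbutanoate | C[C@@H](O)[C@@H](C)C(=O)OC
F2 | step 3 | methyl (2R,3R)-3-[(tert-butyldimethylsilyl)oxy]-2-methylbutanoate | C[C@@H](O[Si](C)(C)C(C)(C)C)[C@@H](C)C(=O)OC
F3 | step 3 | methyl (8R,9R)-9-[(tert-butyldimethylsilyl)oxy]-6,8-dimethyl-3,5,7-trioxodecanoate | C[C@@H](O[Si](C)(C)C(C)(C)C)[C@@H](C)C(=O)C(C)C(=O)CC(=O)CC(=O)OC
F4 | step 3 | methyl 2-[(2S,3R)-3-[(tert-butyldimethylsilyl)oxy]butan-2-yl]-4,6-dihydroxy-3-methylbenzoate | C[C@@H](O[Si](C)(C)C(C)(C)C)[C@@H](C)c1c(C)c(O)cc(O)c1C(=O)OC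
F5 | step 4 | 4-(hydroxymethyl)-5-[(2S,3R)-3-hydroxybutan-2-yl]-6-methylbenzene-1,3-diol | C[C@@H](O)[C@@H](C)c1c(C)c(O)cc(O)c1CO
F6 | step 4 | 2,4-dihydroxy-6-[(2S,3R)-3-hydroxybutan-2-yl]-5-methylbenzaldehyde | C[C@@H](O)[C@@H](C)c1c(C)c(O)cc(O)c1C=O
F7 | step 5 | 7,7'-methylenebis[(3R,4S)-6,8-dihydroxy-3,4,5-trimethyl-3,4-dihydro-1H-isochromen-1-one] | O=C1O[C@H](C)[C@@H](C)c2c(C)c(O)c(Cc3c(O)c(C)c4c(c3O)C(=O)O[C@H](C)[C@H]4C)c(O)c12
F8 | step 5 | (3R,4S)-7-{[(3R,4S)-1,6,8-trihydroxy-3,4,5-trimethyl-3,4-dihydro-1H-isochromen-7-yl]methyl}-6,8-dihydroxy-3,4,5-trimethyl-3,4-dihydro-1H-isochromen-1-one | OC1O[C@H](C)[C@@H](C)c2c(C)c(O)c(Cc3c(O)c(C)c4c(c3O)C(=O)O[C@H](C)[C@H]4C)c(O)c12
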